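**Plan**
- Retrosynthesis: the polyene is cut at C11=C12 and C11'=C12' (two Wittig reactions, C15 + C10 + C15'), each C15 unit at C7=C8 (Horner–Wadsworth–Emmons), and the ring with cis hydroxyl and chain at C1–C2 and C5–C6.
- Enabling feature: in that six-membered ring the C3 ketone and the C5 carbinol are 1,3-related (a masked acetylacetone, C2–C3(O)–C4–C5(O)(CH3)), and the quaternary C1(CH3)2 is bonded to C6, which carries C7. Ring atoms C2–C5 are therefore a 1,3-dioxygenated diene and C1=C6–C7(=O) a β,β-dimethyl enone, matched in polarity for a [4+2] union.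
- Forward: diene and chiral enone are made separately (steps 1–3) and one cycloaddition builds the whole ring (step 4). The auxiliary is excised by glycol cleavage to the C7 aldehyde, and olefination plus reduction give a C15 dienol (step 9) that serves both ends.
- The dienol is desilylated, converted into the cis C15 phosphonium salt and joined to the C10 dialdehyde. For the other end the same dienol is inverted at C5 (enone, epoxidation anti to the side chain, reductive opening) and supplies the trans C15 salt for the last Wittig reaction.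
- Stereochemistry: C6 of both rings from the ketol auxiliary derived from hexahydromandelic acid; C5 of the cis ring from the E geometry of the diene plus endo addition; C5 of the trans ring from substrate-controlled epoxidation; E alkenes from the olefinations with thermal equilibration.

Key step: step 4

Assumption: carotenoid numbering is used (ring C1–C6, chain C7–C15, primes for the second half); read from the SMILES, the two end rings are C5 epimers, (5R,6S) with hydroxyl and chain cis in the ring built by the key step and (5S,6S) with hydroxyl and chain trans in the other.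

**Route**

Step 1
Reactants: 1 (3E)-4-methoxypent-3-en-2-one
Product: 2 (3E)-4-(benzyloxy)pent-3-en-2-one
Conditions: BnOH (3 equiv), TsOH·H2O (cat.), toluene, 60 °C, reduced pressure (MeOH removed)
Reagents that add atoms: benzyl alcohol, OCc1ccccc1
Why: acid-catalysed vinylogous transesterification (addition–elimination at the β-carbon of a β-alkoxy enone), driven by removal of methanol, should give the thermodynamic E isomer with the alkoxy group trans to the acetyl group.

Step 2
Reactants: 2 (3E)-4-(benzyloxy)pent-3-en-2-one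
Product: 3 (3E)-4-(benzyloxy)-2-(tert-butyldimethylsilyloxy)penta-1,3-diene
Conditions: LiN(iPr)2, THF, −78 °C; TBSCl, DMPU, −78 → 0 °C
Reagents that add atoms: tert-butyldimethylsilyl chloride, C[Si](C)(Cl)C(C)(C)C
Why: kinetic deprotonation of a vinylogous ester occurs at the acetyl methyl group, and O-silylation of the cross-conjugated enolate gives the 1-alkoxy-3-silyloxy diene without touching the C3=C4 geometry.

Step 3
Reactants: 4 2-cyclohexyl-2-hydroxyacetic acid; 5 1-bromo-2-methylprop-1-ene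
Product: 7 1-cyclohexyl-1-hydroxy-4-methylpent-3-en-2-one, via (2-methylprop-1-en-1-yl)lithium 6 (not isolated)
Conditions: 5 (3.5 equiv), t-BuLi (7 equiv), Et2O, −78 °C; then 4, THF, −78 → 0 °C; aq. NH4Cl
Reagents that add atoms: none
Why: ketone synthesis by addition of an organolithium to a lithium carboxylate, in which two equivalents of 6 deprotonate the acid and the hydroxyl and the third adds to give a gem-diolate that cannot add again, while the α-stereocentre is held as its alkoxide and should not epimerise.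

Step 4
Reactants: 3 (3E)-4-(benzyloxy)-2-(tert-butyldimethylsilyloxy)penta-1,3-diene; 7 1-cyclohexyl-1-hydroxy-4-methylpent-3-en-2-one (enantiomer matched to the required C6 configuration)
Product: 8 1-[(1S,2R)-2-(benzyloxy)-4-(tert-butyldimethylsilyloxy)-2,6,6-trimethylcyclohex-3-en-1-yl]-2-cyclohexyl-2-hydroxyethan-1-one
Conditions: Me2AlCl (2.2 equiv), CH2Cl2, −78 → −30 °C; aq. NaHCO3
Reagents that add atoms: none
Why: Me2AlCl turns the ketol hydroxyl into a chloro(methyl)aluminium alkoxide that chelates the C7 carbonyl, and this rigid, activated s-cis enone is attacked at its β-carbon C1 by the nucleophilic CH2 terminus C2 of the diene while the oxygen-bearing terminus C5 bonds to the α-carbon C6, in a strongly asynchronous Diels–Alder reaction (Mukaiyama–Michael-like first bond, then collapse of the aluminium enolate onto the oxocarbenium carbon). The closest known reactions are Lewis-acid-promoted cycloadditions of chiral α'-hydroxy enones and the AlCl3-catalysed addition of penta-1,3-diene to mesityl oxide, which shows that a β,β-dimethyl enone accepts a 1-substituted diene in exactly this orientation. The cyclohexene (C1–C6) closes as an intermolecular [4+2] process, suprafacial on both partners; if the second bond lags, it forms by 6-(enolexo)-exo-trig attack of C6 on C5. C6 is set by the auxiliary, because in the planar five-membered chelate the cyclohexyl group covers one face of the enone and the diene adds to the face that carries the carbinol hydrogen (the Re face at C6 is the one that has to react). C5 follows from the E geometry of the diene (benzyloxy outside, methyl inside) together with endo placement of the chelated acyl group, which puts O5 and C7 cis. The step needs regioselectivity, secured because the 3-silyloxy and the 5-benzyloxy groups both polarise the diene toward C2, and C=C over C=O chemoselectivity, secured by the hindered, chelated ketone.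

Step 5
Reactants: 8 1-[(1S,2R)-2-(benzyloxy)-4-(tert-butyldimethylsilyloxy)-2,6,6-trimethylcyclohex-3-en-1-yl]-2-cyclohexyl-2-hydroxyethan-1-one
Product: 9 2-[(1R,2S)-2-(benzyloxy)-4-(tert-butyldimethylsilyloxy)-2,6,6-trimethylcyclohex-3-en-1-yl]-1-cyclohexylethane-1,2-diol (both C2 epimers)
Conditions: LiAlH4, THF, −40 → 0 °C; aq. NaOH work-up
Reagents that add atoms: none
Why: hydride reduction of the ketone turns the α-hydroxy ketone into a 1,2-diol, the handle for removing the auxiliary; both epimers at the new carbinol serve equally, and the silyl enol ether and benzyl ether are inert to hydride.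

Step 6
Reactants: 9 2-[(1R,2S)-2-(benzyloxy)-4-(tert-butyldimethylsilyloxy)-2,6,6-trimethylcyclohex-3-en-1-yl]-1-cyclohexylethane-1,2-diol
Product: 10 2-[(1R,2S)-4-(tert-butyldimethylsilyloxy)-2-hydroxy-2,6,6-trimethylcyclohex-3-en-1-yl]-1-cyclohexylethane-1,2-diol (both C2 epimers)
Conditions: H2 (1 atm), Pd(OH)2/C, EtOAc, rt
Reagents that add atoms: none
Why: hydrogenolysis of the benzyl ether is placed before any C=C bond of the chain exists, and the hindered trisubstituted silyl enol ether should survive it.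

Step 7
Reactants: 10 2-[(1R,2S)-4-(tert-butyldimethylsilyloxy)-2-hydroxy-2,6,6-trimethylcyclohex-3-en-1-yl]-1-cyclohexylethane-1,2-diol
Product: 12 (1S,2R)-4-(tert-butyldimethylsilyloxy)-2,6,6-trimethyl-2-(trimethylsilyloxy)cyclohex-3-ene-1-carbaldehyde, via hydroxy aldehyde 11 (not isolated)
Conditions: NaIO4, NaHCO3, THF–H2O, 0 °C; extraction (CH2Cl2), drying; then N-(trimethylsilyl)imidazole, CH2Cl2, 0 °C → rt
Reagents that add atoms: N-(trimethylsilyl)imidazole, C[Si](C)(C)n1ccnc1
Why: periodate glycol cleavage (Malaprade reaction) removes the auxiliary as cyclohexanecarbaldehyde and reveals the C7 aldehyde under neutral conditions with no substitution at the hindered acyl carbon, and immediate silylation of the tertiary hydroxyl blocks retro-aldol opening in the basic step that follows.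

Step 8
Reactants: 12 (1S,2R)-4-(tert-butyldimethylsilyloxy)-2,6,6-trimethyl-2-(trimethylsilyloxy)cyclohex-3-ene-1-carbaldehyde; 13 ethyl (2E)-4-(diethoxyphosphoryl)-3-methylbut-2-enoate
Product: 14 ethyl (2E,4E)-5-[(1S,2S)-4-(tert-butyldimethylsilyloxy)-2,6,6-trimethyl-2-(trimethylsilyloxy)cyclohex-3-en-1-yl]-3-methylpenta-2,4-dienoate
Conditions: 13, LiN(SiMe3)2, THF–DMPU, −78 °C; then 12, −78 → 0 °C
Reagents that add atoms: none
Why: Horner–Wadsworth–Emmons olefination with the vinylogous C5 phosphonate, the usual C10 → C15 extension of carotenoid chemistry, should give the E alkene at C7=C8 because the weakly basic stabilised anion adds to the aldehyde faster than it removes the shielded C6 hydrogen.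

Step 9
Reactants: 14 ethyl (2E,4E)-5-[(1S,2S)-4-(tert-butyldimethylsilyloxy)-2,6,6-trimethyl-2-(trimethylsilyloxy)cyclohex-3-en-1-yl]-3-methylpenta-2,4-dienoate
Product: 15 (2E,4E)-5-[(1S,2S)-4-(tert-butyldimethylsilyloxy)-2,6,6-trimethyl-2-(trimethylsilyloxy)cyclohex-3-en-1-yl]-3-methylpenta-2,4-dien-1-ol
Conditions: iBu2AlH (2.2 equiv), CH2Cl2, −78 °C; MeOH, aq. KNaC4H4O6
Reagents that add atoms: none
Why: 1,2-reduction of the dienoate to the dienol by iBu2AlH, to which the silyl enol ether (the masked C3 ketone) and the silyl ether are inert.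

Step 10
Reactants: 15 (2E,4E)-5-[(1S,2S)-4-(tert-butyldimethylsilyloxy)-2,6,6-trimethyl-2-(trimethylsilyloxy)cyclohex-3-en-1-yl]-3-methylpenta-2,4-dien-1-ol
Product: 16 (3R,4S)-3-hydroxy-4-[(1E,3E)-5-hydroxy-3-methylpenta-1,3-dien-1-yl]-3,5,5-trimethylcyclohexan-1-one
Conditions: nBu4NF (2.2 equiv), AcOH (2.5 equiv), THF, 0 °C
Reagents that add atoms: none
Why: buffered fluoride desilylation frees the ketone and the tertiary alcohol, since acetic acid protonates the enolate and the alkoxide as they form, and the acid-free medium avoids the ionisation of the allylic C5–O bond that a protic acid would cause in the enol ether.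

Step 11
Reactants: 16 (3R,4S)-3-hydroxy-4-[(1E,3E)-5-hydroxy-3-methylpenta-1,3-dien-1-yl]-3,5,5-trimethylcyclohexan-1-one
Product: 17 {(2E,4E)-5-[(1S,2R)-2-hydroxy-2,6,6-trimethyl-4-oxocyclohexyl]-3-methylpenta-2,4-dien-1-yl}triphenylphosphonium bromide
Conditions: PPh3·HBr (1.05 equiv), MeOH, 0 °C → rt
Reagents that add atoms: triphenylphosphine hydrobromide, Br.c1ccccc1P(c1ccccc1)c1ccccc1
Why: the dienylic alcohol ionises to a pentadienyl cation that PPh3 captures at the primary terminus (the standard preparation of C15 Wittig salts), whereas the tertiary β-hydroxy ketone should not ionise under these mild conditions.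

Step 12
Reactants: 17 {(2E,4E)-5-[(1S,2R)-2-hydroxy-2,6,6-trimethyl-4-oxocyclohexyl]-3-methylpenta-2,4-dien-1-yl}triphenylphosphonium bromide; 18 (2E,4E,6E)-2,7-dimethylocta-2,4,6-trienedial
Product: 19 (2E,4E,6E,8E,10E,12E)-13-[(1S,2R)-2-hydroxy-2,6,6-trimethyl-4-oxocyclohexyl]-2,7,11-trimethyltrideca-2,4,6,8,10,12-hexaenal
Conditions: 18 (3 equiv), 1,2-epoxybutane, EtOH, 70 °C; then heptane, 90 °C
Reagents that add atoms: none
Why: base-free Wittig reaction in which the epoxide traps HBr and releases the semi-stabilised ylide, which should react with an aldehyde far faster than with the ring ketone; excess dialdehyde holds the reaction at mono-olefination and heating equilibrates the new C11=C12 bond to E.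

Step 13
Reactants: 15 (2E,4E)-5-[(1S,2S)-4-(tert-butyldimethylsilyloxy)-2,6,6-trimethyl-2-(trimethylsilyloxy)cyclohex-3-en-1-yl]-3-methylpenta-2,4-dien-1-ol
Product: 20 (2E,4E)-5-[(1S,2S)-4-(tert-butyldimethylsilyloxy)-2,6,6-trimethyl-2-(trimethylsilyloxy)cyclohex-3-en-1-yl]-3-methylpenta-2,4-dien-1-yl acetate
Conditions: Ac2O, pyridine, DMAP (cat.), CH2Cl2, 0 °C
Reagents that add atoms: acetic anhydride, CC(=O)OC(C)=O
Why: acetylation makes the dienylic oxygen a poorer leaving group under dilute acid, so that the chain survives the acidic unmasking of the ring in the next step.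

Step 14
Reactants: 20 (2E,4E)-5-[(1S,2S)-4-(tert-butyldimethylsilyloxy)-2,6,6-trimethyl-2-(trimethylsilyloxy)cyclohex-3-en-1-yl]-3-methylpenta-2,4-dien-1-yl acetate
Product: 21 (2E,4E)-3-methyl-5-[(1S)-2,6,6-trimethyl-4-oxocyclohex-2-en-1-yl]penta-2,4-dien-1-yl acetate
Conditions: 0.5 M HCl, THF–H2O, 0 °C → rt
Reagents that add atoms: none
Why: acid hydrolysis of the silyl enol ether with loss of the β-silyloxy group (ionisation of the allylic C5–O bond), the usual unmasking of a 1-oxy-3-silyloxy diene cycloadduct to a cyclohexenone, leaves C6 untouched.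

Step 15
Reactants: 21 (2E,4E)-3-methyl-5-[(1S)-2,6,6-trimethyl-4-oxocyclohex-2-en-1-yl]penta-2,4-dien-1-yl acetate
Product: 22 (1R,5S,6R)-5-[(1E,3E)-5-hydroxy-3-methylpenta-1,3-dien-1-yl]-4,4,6-trimethyl-7-oxabicyclo[4.1.0]heptan-2-one
Conditions: H2O2 (30 %), NaOH (0.3 equiv), MeOH, 0 °C
Reagents that add atoms: hydrogen peroxide, OO
Why: Weitz–Scheffer epoxidation, in which hydroperoxide adds to C5 on the face opposite the C6 side chain (held pseudoaxial by strain with the C5 methyl and the C1 methyls), should place the epoxide oxygen trans to the chain, the acetate being removed by methanolysis in the same medium.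

Step 16
Reactants: 22 (1R,5S,6R)-5-[(1E,3E)-5-hydroxy-3-methylpenta-1,3-dien-1-yl]-4,4,6-trimethyl-7-oxabicyclo[4.1.0]heptan-2-one
Product: 23 (3S,4S)-3-hydroxy-4-[(1E,3E)-5-hydroxy-3-methylpenta-1,3-dien-1-yl]-3,5,5-trimethylcyclohexan-1-one
Conditions: SmI2 (2.5 equiv), THF–MeOH, −90 °C
Reagents that add atoms: none
Why: single-electron reduction of the α,β-epoxy ketone cleaves only the Cα–O bond, so the β-hydroxy ketone keeps the C5 configuration set in step 15.

Step 17
Reactants: 23 (3S,4S)-3-hydroxy-4-[(1E,3E)-5-hydroxy-3-methylpenta-1,3-dien-1-yl]-3,5,5-trimethylcyclohexan-1-one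
Product: 24 {(2E,4E)-5-[(1S,2S)-2-hydroxy-2,6,6-trimethyl-4-oxocyclohexyl]-3-methylpenta-2,4-dien-1-yl}triphenylphosphonium bromide
Conditions: PPh3·HBr (1.05 equiv), MeOH, 0 °C → rt
Reagents that add atoms: triphenylphosphine hydrobromide, Br.c1ccccc1P(c1ccccc1)c1ccccc1
Why: the same acid-mediated substitution of the dienylic alcohol by PPh3 as in step 11.

Step 18
Reactants: 19 (2E,4E,6E,8E,10E,12E)-13-[(1S,2R)-2-hydroxy-2,6,6-trimethyl-4-oxocyclohexyl]-2,7,11-trimethyltrideca-2,4,6,8,10,12-hexaenal; 24 {(2E,4E)-5-[(1S,2S)-2-hydroxy-2,6,6-trimethyl-4-oxocyclohexyl]-3-methylpenta-2,4-dien-1-yl}triphenylphosphonium bromide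
Product: 25 (all-E)-(5R,6S,5'S,6'S)-5,5'-dihydroxy-5,6,5',6'-tetrahydro-β,β-carotene-3,3'-dione
Conditions: 1,2-epoxybutane, EtOH, 70 °C; then heptane, 90 °C
Reagents that add atoms: none
Why: second base-free Wittig reaction, which should join the two halves at C11=C12 without touching either β-hydroxy ketone, the polyene equilibrating to all-E on heating.

**Compound list**
1 | (3E)-4-methoxypent-3-en-2-one | CC(=O)/C=C(C)/OC | starting material
2 | (3E)-4-(benzyloxy)pent-3-en-2-one | CC(=O)/C=C(C)/OCc1ccccc1 | intermediate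
3 | (3E)-4-(benzyloxy)-2-(tert-butyldimethylsilyloxy)penta-1,3-diene | C=C(O[Si](C)(C)C(C)(C)C)/C=C(C)/OCc1ccccc1 | intermediate
4 | 2-cyclohexyl-2-hydroxyacetic acid (one enantiomer; configuration of the auxiliary not encoded in the SMILES of 4, 7–10, F6 and F7) | OC(=O)C(O)C1CCCCC1 | starting material
5 | 1-bromo-2-methylprop-1-ene | CC(C)=CBr | starting material
6 | (2-methylprop-1-en-1-yl)lithium | [Li]C=C(C)C | intermediate
7 | 1-cyclohexyl-1-hydroxy-4-methylpent-3-en-2-one | CC(C)=CC(=O)C(O)C1CCCCC1 | intermediate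
8 | 1-[(1S,2R)-2-(benzyloxy)-4-(tert-butyldimethylsilyloxy)-2,6,6-trimethylcyclohex-3-en-1-yl]-2-cyclohexyl-2-hydroxyethan-1-one | O=C(C(O)C1CCCCC1)[C@H]2C(C)(C)CC(O[Si](C)(C)C(C)(C)C)=C[C@@]2(C)OCc3ccccc3 | intermediate
9 | 2-[(1R,2S)-2-(benzyloxy)-4-(tert-butyldimethylsilyloxy)-2,6,6-trimethylcyclohex-3-en-1-yl]-1-cyclohexylethane-1,2-diol, both C2 epimers | OC(C(O)C1CCCCC1)[C@H]2C(C)(C)CC(O[Si](C)(C)C(C)(C)C)=C[C@@]2(C)OCc3ccccc3 | intermediate
10 | 2-[(1R,2S)-4-(tert-butyldimethylsilyloxy)-2-hydroxy-2,6,6-trimethylcyclohex-3-en-1-yl]-1-cyclohexylethane-1,2-diol, both C2 epimers | OC(C(O)C1CCCCC1)[C@H]2C(C)(C)CC(O[Si](C)(C)C(C)(C)C)=C[C@@]2(C)O | intermediate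
11 | (1S,2R)-4-(tert-butyldimethylsilyloxy)-2-hydroxy-2,6,6-trimethylcyclohex-3-ene-1-carbaldehyde | O=C[C@H]1C(C)(C)CC(O[Si](C)(C)C(C)(C)C)=C[C@@]1(C)O | intermediate
12 | (1S,2R)-4-(tert-butyldimethylsilyloxy)-2,6,6-trimethyl-2-(trimethylsilyloxy)cyclohex-3-ene-1-carbaldehyde | O=C[C@H]1C(C)(C)CC(O[Si](C)(C)C(C)(C)C)=C[C@@]1(C)O[Si](C)(C)C | intermediate
13 | ethyl (2E)-4-(diethoxyphosphoryl)-3-methylbut-2-enoate | CCOC(=O)/C=C(C)/CP(=O)(OCC)OCC | starting material
14 | ethyl (2E,4E)-5-[(1S,2S)-4-(tert-butyldimethylsilyloxy)-2,6,6-trimethyl-2-(trimethylsilyloxy)cyclohex-3-en-1-yl]-3-methylpenta-2,4-dienoate | CCOC(=O)/C=C(C)/C=C/[C@H]1C(C)(C)CC(O[Si](C)(C)C(C)(C)C)=C[C@@]1(C)O[Si](C)(C)C | intermediate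
15 | (2E,4E)-5-[(1S,2S)-4-(tert-butyldimethylsilyloxy)-2,6,6-trimethyl-2-(trimethylsilyloxy)cyclohex-3-en-1-yl]-3-methylpenta-2,4-dien-1-ol | OC/C=C(C)/C=C/[C@H]1C(C)(C)CC(O[Si](C)(C)C(C)(C)C)=C[C@@]1(C)O[Si](C)(C)C | intermediate
16 | (3R,4S)-3-hydroxy-4-[(1E,3E)-5-hydroxy-3-methylpenta-1,3-dien-1-yl]-3,5,5-trimethylcyclohexan-1-one | OC/C=C(C)/C=C/[C@H]1C(C)(C)CC(=O)C[C@@]1(C)O | intermediate
17 | {(2E,4E)-5-[(1S,2R)-2-hydroxy-2,6,6-trimethyl-4-oxocyclohexyl]-3-methylpenta-2,4-dien-1-yl}triphenylphosphonium bromide | [Br-].C(/C=C(C)/C=C/[C@H]1C(C)(C)CC(=O)C[C@@]1(C)O)[P+](c2ccccc2)(c3ccccc3)c4ccccc4 | intermediate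
18 | (2E,4E,6E)-2,7-dimethylocta-2,4,6-trienedial | O=C/C(C)=C/C=C/C=C(C)/C=O | starting material
19 | (2E,4E,6E,8E,10E,12E)-13-[(1S,2R)-2-hydroxy-2,6,6-trimethyl-4-oxocyclohexyl]-2,7,11-trimethyltrideca-2,4,6,8,10,12-hexaenal | O=C/C(C)=C/C=C/C=C(C)/C=C/C=C(C)/C=C/[C@H]1C(C)(C)CC(=O)C[C@@]1(C)O | intermediate
20 | (2E,4E)-5-[(1S,2S)-4-(tert-butyldimethylsilyloxy)-2,6,6-trimethyl-2-(trimethylsilyloxy)cyclohex-3-en-1-yl]-3-methylpenta-2,4-dien-1-yl acetate | CC(=O)OC/C=C(C)/C=C/[C@H]1C(C)(C)CC(O[Si](C)(C)C(C)(C)C)=C[C@@]1(C)O[Si](C)(C)C | intermediate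
21 | (2E,4E)-3-methyl-5-[(1S)-2,6,6-trimethyl-4-oxocyclohex-2-en-1-yl]penta-2,4-dien-1-yl acetate | CC(=O)OC/C=C(C)/C=C/[C@H]1C(C)(C)CC(=O)C=C1C | intermediate
22 | (1R,5S,6R)-5-[(1E,3E)-5-hydroxy-3-methylpenta-1,3-dien-1-yl]-4,4,6-trimethyl-7-oxabicyclo[4.1.0]heptan-2-one | OC/C=C(C)/C=C/[C@H]1C(C)(C)CC(=O)[C@@H]2O[C@]12C | intermediate
23 | (3S,4S)-3-hydroxy-4-[(1E,3E)-5-hydroxy-3-methylpenta-1,3-dien-1-yl]-3,5,5-trimethylcyclohexan-1-one | OC/C=C(C)/C=C/[C@H]1C(C)(C)CC(=O)C[C@]1(C)O | intermediate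
24 | {(2E,4E)-5-[(1S,2S)-2-hydroxy-2,6,6-trimethyl-4-oxocyclohexyl]-3-methylpenta-2,4-dien-1-yl}triphenylphosphonium bromide | [Br-].C(/C=C(C)/C=C/[C@H]1C(C)(C)CC(=O)C[C@]1(C)O)[P+](c2ccccc2)(c3ccccc3)c4ccccc4 | intermediate
25 | (all-E)-(5R,6S,5'S,6'S)-5,5'-dihydroxy-5,6,5',6'-tetrahydro-β,β-carotene-3,3'-dione | CC(/C=C/C=C(C)/C=C/[C@H]1C(C)(C)CC(=O)C[C@]1(C)O)=C\C=C\C=C(C)\C=C\C=C(C)\C=C\[C@H]1C(C)(C)CC(=O)C[C@@]1(C)O | target

**Count and risks**
Total step count: 18. Longest linear sequence: 14 steps (1, 2, 4, 5, 6, 7, 8, 9, 13, 14, 15, 16, 17, 18).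

Steps most likely to fail:

1. Step 4. Both partners are hindered (β,β-dimethyl enone, diene with an inside methyl), so the addition may be slow, may stop after the first C–C bond with loss of the silyl group, or may proceed with poor facial or endo selectivity. Fallback, from 3 back to 12: the auxiliary and the Lewis acid are given up, and diene 3 is combined with 3-methylbut-2-enal without catalyst under high pressure (about 15 kbar, CH2Cl2, 25 °C). This concerted thermal cycloaddition should give the racemic endo adduct rac-(1S,2R)-2-(benzyloxy)-4-(tert-butyldimethylsilyloxy)-2,6,6-trimethylcyclohex-3-ene-1-carbaldehyde F1. Reduction with NaBH4 (EtOH, 0 °C) gives rac-[(1R,2S)-2-(benzyloxy)-4-(tert-butyldimethylsilyloxy)-2,6,6-trimethylcyclohex-3-en-1-yl]methanol F2. The enantiomers are separated by preparative chromatography on a chiral stationary phase to give [(1R,2S)-2-(benzyloxy)-4-(tert-butyldimethylsilyloxy)-2,6,6-trimethylcyclohex-3-en-1-yl]methanol F3. Oxidation with nPr4N[RuO4] and N-methylmorpholine N-oxide returns the single-enantiomer aldehyde (1S,2R)-2-(benzyloxy)-4-(tert-butyldimethylsilyloxy)-2,6,6-trimethylcyclohex-3-ene-1-carbaldehyde F4. Hydrogenolysis (H2, Pd(OH)2/C) then gives 11, and silylation as in step 7 gives 12.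

2. Step 15. The C6 hydrogen of 21 is doubly allylic and γ to the ketone, so base may epimerise C6 or move the ring double bond into conjugation with the chain, and the facial preference of the epoxidation may be modest. Fallback, from 7 back to 23: the trans ring is made by the same cycloaddition with the geometric isomer of the diene. (Z)-4-(trimethylsilyloxy)pent-3-en-2-one is silylated (LiN(iPr)2, TBSCl) to (3Z)-2-(tert-butyldimethylsilyloxy)-4-(trimethylsilyloxy)penta-1,3-diene F5, in which the oxygen at C5 sits inside, so that endo addition to 7 (enantiomer as required for C6; Me2AlCl) should give the trans adduct 2-cyclohexyl-2-hydroxy-1-[(1S,2S)-4-(tert-butyldimethylsilyloxy)-2,6,6-trimethyl-2-(trimethylsilyloxy)cyclohex-3-en-1-yl]ethan-1-one F6. LiAlH4 gives 1-cyclohexyl-2-[(1R,2R)-4-(tert-butyldimethylsilyloxy)-2,6,6-trimethyl-2-(trimethylsilyloxy)cyclohex-3-en-1-yl]ethane-1,2-diol F7, and NaIO4 gives (1S,2S)-4-(tert-butyldimethylsilyloxy)-2,6,6-trimethyl-2-(trimethylsilyloxy)cyclohex-3-ene-1-carbaldehyde F8. Olefination with 13 as in step 8 gives ethyl (2E,4E)-5-[(1S,2R)-4-(tert-butyldimethylsilyloxy)-2,6,6-trimethyl-2-(trimethylsilyloxy)cyclohex-3-en-1-yl]-3-methylpenta-2,4-dienoate F9, iBu2AlH gives (2E,4E)-5-[(1S,2R)-4-(tert-butyldimethylsilyloxy)-2,6,6-trimethyl-2-(trimethylsilyloxy)cyclohex-3-en-1-yl]-3-methylpenta-2,4-dien-1-ol F10, and buffered fluoride as in step 10 gives 23.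

3. Step 8. The aldehyde is flanked by two fully substituted carbons and carries a β-silyloxy group, so addition may be slow and the base may instead cause β-elimination of silanolate or epimerisation at C6. Fallback, from 12 back to 14: the C5 unit is added in two stages. A base-free Wittig reaction with the stable ylide 1-(triphenylphosphoranylidene)propan-2-one (toluene, 80 °C) gives (3E)-4-[(1S,2S)-4-(tert-butyldimethylsilyloxy)-2,6,6-trimethyl-2-(trimethylsilyloxy)cyclohex-3-en-1-yl]but-3-en-2-one F11. Its methyl ketone no longer has an acidic hydrogen next to the ring and is olefinated with triethyl phosphonoacetate (NaH, THF) to give 14 after removal of the 2Z isomer.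

Further compounds
F1 | step 4 | rac-(1S,2R)-2-(benzyloxy)-4-(tert-butyldimethylsilyloxy)-2,6,6-trimethylcyclohex-3-ene-1-carbaldehyde | O=C[C@H]1C(C)(C)CC(O[Si](C)(C)C(C)(C)C)=C[C@@]1(C)OCc2ccccc2
F2 | step 4 | rac-[(1R,2S)-2-(benzyloxy)-4-(tert-butyldimethylsilyloxy)-2,6,6-trimethylcyclohex-3-en-1-yl]methanol | OC[C@H]1C(C)(C)CC(O[Si](C)(C)C(C)(C)C)=C[C@@]1(C)OCc2ccccc2
F3 | step 4 | [(1R,2S)-2-(benzyloxy)-4-(tert-butyldimethylsilyloxy)-2,6,6-trimethylcyclohex-3-en-1-yl]methanol | OC[C@H]1C(C)(C)CC(O[Si](C)(C)C(C)(C)C)=C[C@@]1(C)OCc2ccccc2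
F4 | step 4 | (1S,2R)-2-(benzyloxy)-4-(tert-butyldimethylsilyloxy)-2,6,6-trimethylcyclohex-3-ene-1-carbaldehyde | O=C[C@H]1C(C)(C)CC(O[Si](C)(C)C(C)(C)C)=C[C@@]1(C)OCc2ccccc2
F5 | step 15 | (3Z)-2-(tert-butyldimethylsilyloxy)-4-(trimethylsilyloxy)penta-1,3-diene | C=C(O[Si](C)(C)C(C)(C)C)/C=C(C)\O[Si](C)(C)C
F6 | step 15 | 2-cyclohexyl-2-hydroxy-1-[(1S,2S)-4-(tert-butyldimethylsilyloxy)-2,6,6-trimethyl-2-(trimethylsilyloxy)cyclohex-3-en-1-yl]ethan-1-one | O=C(C(O)C1CCCCC1)[C@H]2C(C)(C)CC(O[Si](C)(C)C(C)(C)C)=C[C@]2(C)O[Si](C)(C)C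
F7 | step 15 | 1-cyclohexyl-2-[(1R,2R)-4-(tert-butyldimethylsilyloxy)-2,6,6-trimethyl-2-(trimethylsilyloxy)cyclohex-3-en-1-yl]ethane-1,2-diol, both C2 epimers | OC(C(O)C1CCCCC1)[C@H]2C(C)(C)CC(O[Si](C)(C)C(C)(C)C)=C[C@]2(C)O[Si](C)(C)C
F8 | step 15 | (1S,2S)-4-(tert-butyldimethylsilyloxy)-2,6,6-trimethyl-2-(trimethylsilyloxy)cyclohex-3-ene-1-carbaldehyde | O=C[C@H]1C(C)(C)CC(O[Si](C)(C)C(C)(C)C)=C[C@]1(C)O[Si](C)(C)C
F9 | step 15 | ethyl (2E,4E)-5-[(1S,2R)-4-(tert-butyldimethylsilyloxy)-2,6,6-trimethyl-2-(trimethylsilyloxy)cyclohex-3-en-1-yl]-3-methylpenta-2,4-dienoate | CCOC(=O)/C=C(C)/C=C/[C@H]1C(C)(C)CC(O[Si](C)(C)C(C)(C)C)=C[C@]1(C)O[Si](C)(C)C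
F10 | step 15 | (2E,4E)-5-[(1S,2R)-4-(tert-butyldimethylsilyloxy)-2,6,6-trimethyl-2-(trimethylsilyloxy)cyclohex-3-en-1-yl]-3-methylpenta-2,4-dien-1-ol | OC/C=C(C)/C=C/[C@H]1C(C)(C)CC(O[Si](C)(C)C(C)(C)C)=C[C@]1(C)O[Si](C)(C)C
F11 | step 8 | (3E)-4-[(1S,2S)-4-(tert-butyldimethylsilyloxy)-2,6,6-trimethyl-2-(trimethylsilyloxy)cyclohex-3-en-1-yl]but-3-en-2-one | CC(=O)/C=C/[C@H]1C(C)(C)CC(O[Si](C)(C)C(C)(C)C)=C[C@@]1(C)O[Si](C)(C)C
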